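**Retrosynthetic overview**

1. Target 18 is a cis-fused decalin, (5R,6R,9R,10S) in drimane-type labels (ring A = C1–C5, C10; ring B = C5–C10; C11 = CO2H carbon on C9; C12 = CHO carbon on C8). The angular CH3, H-5, O-6 and O-9 all lie on one face.
2. 18 ⇐ fluoride-labile C11 ester 16 ⇐ C12 methyl oxidation of 14 ⇐ acylation of cis-1,4-diol 12 with trienoic acid 13.
3. 12 ⇐ endoperoxide 11 ⇐ sensitised singlet-oxygen [4+2] on the ring B dienoate 10 (photochemical key step: both C–O bonds, C6 and C9) ⇐ dienyl triflate 9 + CO ⇐ enone 8.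
4. 8 ⇐ ring A closure at C3–C4 (new manganese/nickel ring-closing hydroalkylation that also builds the gem-dimethyl carbon) ⇐ 6 ⇐ (S)-carvone 1 by two enolate alkylations (C1–C3 chain first, CH3 second).
5. Ring order: ring B is bought as (S)-carvone, ring A is closed second. C5 is bought; C10, then C6 and C9, are relayed from it.

Assumption: the target is the open hydroxy acid–enal drawn in the SMILES (it may equilibrate with its cyclic lactol tautomer), and (2E,4E,6E)-octa-2,4,6-trienoic acid is a catalogue compound.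

**Route**

Step 1
Reactants: 1 (S)-(+)-carvone; 2 1-chloro-3-iodopropane
Product: 4 (5S,6R)-6-(3-chloropropyl)-2-methyl-5-(prop-1-en-2-yl)cyclohex-2-en-1-one, via carvone lithium enolate 3 (not isolated)
Conditions: LiN(iPr)2 (1.1 equiv), THF, −78 °C; then 2 (1.5 equiv), DMPU, −78 → −20 °C
Reagents that add atoms: none
Why: Kinetic α′-deprotonation gives the cross-conjugated enolate, which is alkylated (SN2) only at the C–I end of 2; the new C10 centre (mainly trans to isopropenyl) is flattened again in step 2, so both epimers are used.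

Step 2
Reactants: 4 (5S,6R)-6-(3-chloropropyl)-2-methyl-5-(prop-1-en-2-yl)cyclohex-2-en-1-one
Product: 6 (5R,6S)-6-(3-chloropropyl)-2,6-dimethyl-5-(prop-1-en-2-yl)cyclohex-2-en-1-one, via tetrasubstituted lithium enolate 5 (not isolated)
Conditions: LiN(iPr)2 (1.2 equiv), THF, −78 °C; MeI (4 equiv), DMPU, −78 → −30 °C
Reagents that add atoms: iodomethane, CI
Why: Enolate alkylation: in 5 the C5 isopropenyl group sits pseudoaxial (A1,2 strain) and shields one face, so CH3 enters anti to it and the chloropropyl chain ends up cis to the isopropenyl carbon, which fixes quaternary C10 with CH3 on the face of H-5 (substrate control from the bought C5 centre); the primary chloride is inert to the enolate at this temperature.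

Step 3
Reactants: 6 (5R,6S)-6-(3-chloropropyl)-2,6-dimethyl-5-(prop-1-en-2-yl)cyclohex-2-en-1-one
Product: 8 (4aR,8aS)-2,5,5,8a-tetramethyl-4a,5,6,7,8,8a-hexahydronaphthalen-1(4H)-one, via primary iodide 7 (not isolated)
Conditions: NaI (3 equiv), DMA, 80 °C; then Mn(dpm)3 (20 mol %), Ni(acac)2 (10 mol %), PhSiH3 (2 equiv), DMA/1,2-dichloroethane (0.02 M), 25 °C
Reagents that add atoms: none
Why: Proposed new method: a ring-closing Markovnikov hydroalkylation in which the trivalent manganese hydride made from Mn(dpm)3 and PhSiH3 transfers a hydrogen atom to the CH2 terminus of the isopropenyl group (the only unhindered 1,1-disubstituted alkene; the trisubstituted enone alkene reacts more slowly), the resulting tertiary C4 radical is captured by the alkylnickel formed from the primary C3–I bond at low-valent nickel, and C(sp3)–C(sp3) reductive elimination from the seven-membered nickelacycle closes ring A and creates the gem-dimethyl quaternary carbon without touching C5 or C10 (the cis ring fusion is already fixed in 6); the closest known reaction type is the intermolecular manganese/nickel dual-catalytic MHAT hydroalkylation of 1,1-disubstituted olefins with primary alkyl iodides to give quaternary carbons, which has not been used as a ring closure or beside an enone.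

Step 4
Reactants: 8 (4aR,8aS)-2,5,5,8a-tetramethyl-4a,5,6,7,8,8a-hexahydronaphthalen-1(4H)-one
Product: 9 (4aR,8aS)-2,5,5,8a-tetramethyl-4a,5,6,7,8,8a-hexahydronaphthalen-1-yl trifluoromethanesulfonate
Conditions: Tf2O (1.3 equiv), 2,6-di-tert-butyl-4-methylpyridine (1.5 equiv), CH2Cl2, 0 → 25 °C
Reagents that add atoms: trifluoromethanesulfonic anhydride, O=S(=O)(OS(=O)(=O)C(F)(F)F)C(F)(F)F
Why: Dienol triflate formation (O-triflation of the enone, then γ-deprotonation at C6 by the hindered base) can only give the through-conjugated C6=C7–C8=C9 diene because C10 is quaternary; no stereocentre is touched.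

Step 5
Reactants: 9 (4aR,8aS)-2,5,5,8a-tetramethyl-4a,5,6,7,8,8a-hexahydronaphthalen-1-yl trifluoromethanesulfonate
Product: 10 2-(trimethylsilyl)ethyl (4aR,8aS)-2,5,5,8a-tetramethyl-4a,5,6,7,8,8a-hexahydronaphthalene-1-carboxylate
Conditions: Pd(OAc)2 (10 mol %), PPh3 (25 mol %), CO (1 atm), Me3SiCH2CH2OH (5 equiv), Et3N (2 equiv), DMF, 65 °C
Reagents that add atoms: carbon monoxide, [C-]#[O+]; 2-(trimethylsilyl)ethanol, C[Si](C)(C)CCO
Why: Palladium-catalysed alkoxycarbonylation (zerovalent palladium inserts into C9–OTf, CO inserts, the acylpalladium is trapped by the alcohol) installs C11 as a fluoride-labile ester; the ring-fusion centres are untouched.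

Step 6
Reactants: 10 2-(trimethylsilyl)ethyl (4aR,8aS)-2,5,5,8a-tetramethyl-4a,5,6,7,8,8a-hexahydronaphthalene-1-carboxylate
Product: 12 2-(trimethylsilyl)ethyl (1S,4R,4aR,8aS)-1,4-dihydroxy-2,5,5,8a-tetramethyl-1,4,4a,5,6,7,8,8a-octahydronaphthalene-1-carboxylate, via endoperoxide 11 (not isolated)
Conditions: O2, tetraphenylporphyrin (1 mol %), hν (white LED), CH2Cl2, −20 °C; then Zn, AcOH, 0 °C
Reagents that add atoms: dioxygen, O=O
Why: Dye-sensitised photooxygenation: singlet oxygen adds [4+2] across the s-cis ring B diene from the convex face of the cis-fused bicycle (the face of the angular CH3 and H-5; the other face is covered by ring A and its gem-dimethyl carbon), so the C6–O and C9–O bonds form together and cis to the angular methyl, and Zn/AcOH then reduces only the O–O bond to the cis-1,4-diol.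

Step 7
Reactants: 12 2-(trimethylsilyl)ethyl (1S,4R,4aR,8aS)-1,4-dihydroxy-2,5,5,8a-tetramethyl-1,4,4a,5,6,7,8,8a-octahydronaphthalene-1-carboxylate; 13 (2E,4E,6E)-octa-2,4,6-trienoic acid
Product: 14 2-(trimethylsilyl)ethyl (1S,4R,4aR,8aS)-1-hydroxy-2,5,5,8a-tetramethyl-4-[(2E,4E,6E)-octa-2,4,6-trienoyloxy]-1,4,4a,5,6,7,8,8a-octahydronaphthalene-1-carboxylate
Conditions: DCC (1.5 equiv), DMAP (0.2 equiv), CH2Cl2, 0 → 25 °C
Reagents that add atoms: none
Why: Steglich esterification acylates only the secondary allylic C6–OH (the tertiary C9–OH beside the ester and quaternary C10 is inert), with retention at C6 and without touching the E,E,E-triene.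

Step 8
Reactants: 14 2-(trimethylsilyl)ethyl (1S,4R,4aR,8aS)-1-hydroxy-2,5,5,8a-tetramethyl-4-[(2E,4E,6E)-octa-2,4,6-trienoyloxy]-1,4,4a,5,6,7,8,8a-octahydronaphthalene-1-carboxylate
Product: 16 2-(trimethylsilyl)ethyl (1R,4R,4aR,8aS)-2-formyl-1-hydroxy-5,5,8a-trimethyl-4-[(2E,4E,6E)-octa-2,4,6-trienoyloxy]-1,4,4a,5,6,7,8,8a-octahydronaphthalene-1-carboxylate, via allylic alcohol 15 (not isolated)
Conditions: SeO2 (2.2 equiv), pyridine (0.3 equiv), 1,4-dioxane, 80 °C
Reagents that add atoms: selenium dioxide, O=[Se]=O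
Why: Riley allylic oxidation (ene reaction at C7, then [2,3]-sigmatropic shift): the only allylic C–H bonds on the more substituted alkene terminus are those of the C12 methyl (C9 is quaternary; C6–H is on the other terminus and deactivated by the acyloxy group), and the primary allylic alcohol 15 is oxidised on to the enal in the same flask, with the hindered C11 ester and the pyridine buffer holding back lactonisation; no stereocentre is involved.

Step 9
Reactants: 16 2-(trimethylsilyl)ethyl (1R,4R,4aR,8aS)-2-formyl-1-hydroxy-5,5,8a-trimethyl-4-[(2E,4E,6E)-octa-2,4,6-trienoyloxy]-1,4,4a,5,6,7,8,8a-octahydronaphthalene-1-carboxylate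
Product: 18 (1R,4R,4aR,8aS)-2-formyl-1-hydroxy-5,5,8a-trimethyl-4-[(2E,4E,6E)-octa-2,4,6-trienoyloxy]-1,4,4a,5,6,7,8,8a-octahydronaphthalene-1-carboxylic acid, via tetrabutylammonium carboxylate 17 (not isolated)
Conditions: Bu4NF (2.5 equiv), THF, 0 °C; then aq. HCl to pH 3
Reagents that add atoms: none
Why: Fluoride-induced fragmentation of the 2-(trimethylsilyl)ethyl ester (attack at silicon, loss of ethene) frees the carboxylate under conditions too mild to hydrolyse the trienoate, and acidification gives the acid; C9 is quaternary and C6 is not enolised at 0 °C, so all four stereocentres are kept.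

**Compound list**

1 | (S)-(+)-carvone, (5S)-2-methyl-5-(prop-1-en-2-yl)cyclohex-2-en-1-one | C=C(C)[C@H]1CC=C(C)C(=O)C1 | starting material
2 | 1-chloro-3-iodopropane | ClCCCI | starting material
3 | lithium (3S)-6-methyl-3-(prop-1-en-2-yl)cyclohexa-1,5-dien-1-olate | C=C(C)[C@H]1CC=C(C)C(O[Li])=C1 | intermediate
4 | (5S,6R)-6-(3-chloropropyl)-2-methyl-5-(prop-1-en-2-yl)cyclohex-2-en-1-one (major trans epimer; used with its C6 epimer) | C=C(C)[C@H]1CC=C(C)C(=O)[C@@H]1CCCCl | intermediate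
5 | lithium (3R)-2-(3-chloropropyl)-6-methyl-3-(prop-1-en-2-yl)cyclohexa-1,5-dien-1-olate | C=C(C)[C@H]1CC=C(C)C(O[Li])=C1CCCCl | intermediate
6 | (5R,6S)-6-(3-chloropropyl)-2,6-dimethyl-5-(prop-1-en-2-yl)cyclohex-2-en-1-one (CH3 trans, chain cis to isopropenyl) | C=C(C)[C@H]1CC=C(C)C(=O)[C@@]1(C)CCCCl | intermediate
7 | (5R,6S)-6-(3-iodopropyl)-2,6-dimethyl-5-(prop-1-en-2-yl)cyclohex-2-en-1-one | C=C(C)[C@H]1CC=C(C)C(=O)[C@@]1(C)CCCI | intermediate
8 | (4aR,8aS)-2,5,5,8a-tetramethyl-4a,5,6,7,8,8a-hexahydronaphthalen-1(4H)-one (cis-fused) | C1C=C(C)C(=O)[C@@]2(C)CCCC(C)(C)[C@@H]12 | intermediate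
9 | (4aR,8aS)-2,5,5,8a-tetramethyl-4a,5,6,7,8,8a-hexahydronaphthalen-1-yl trifluoromethanesulfonate | C1=CC(C)=C(OS(=O)(=O)C(F)(F)F)[C@@]2(C)CCCC(C)(C)[C@@H]12 | intermediate
10 | 2-(trimethylsilyl)ethyl (4aR,8aS)-2,5,5,8a-tetramethyl-4a,5,6,7,8,8a-hexahydronaphthalene-1-carboxylate | C1=CC(C)=C(C(=O)OCC[Si](C)(C)C)[C@@]2(C)CCCC(C)(C)[C@@H]12 | intermediate
11 | 2-(trimethylsilyl)ethyl (1S,4R,4aR,8aS)-2,5,5,8a-tetramethyl-1,4,4a,5,6,7,8,8a-octahydro-1,4-epidioxynaphthalene-1-carboxylate | O1[C@@H]2C=C(C)[C@@](O1)(C(=O)OCC[Si](C)(C)C)[C@@]3(C)CCCC(C)(C)[C@@H]23 | intermediate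
12 | 2-(trimethylsilyl)ethyl (1S,4R,4aR,8aS)-1,4-dihydroxy-2,5,5,8a-tetramethyl-1,4,4a,5,6,7,8,8a-octahydronaphthalene-1-carboxylate | O[C@@H]1C=C(C)[C@@](O)(C(=O)OCC[Si](C)(C)C)[C@@]2(C)CCCC(C)(C)[C@@H]12 | intermediate
13 | (2E,4E,6E)-octa-2,4,6-trienoic acid | C/C=C/C=C/C=C/C(=O)O | starting material
14 | 2-(trimethylsilyl)ethyl (1S,4R,4aR,8aS)-1-hydroxy-2,5,5,8a-tetramethyl-4-[(2E,4E,6E)-octa-2,4,6-trienoyloxy]-1,4,4a,5,6,7,8,8a-octahydronaphthalene-1-carboxylate | C/C=C/C=C/C=C/C(=O)O[C@@H]1C=C(C)[C@@](O)(C(=O)OCC[Si](C)(C)C)[C@@]2(C)CCCC(C)(C)[C@@H]12 | intermediate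
15 | 2-(trimethylsilyl)ethyl (1R,4R,4aR,8aS)-1-hydroxy-2-(hydroxymethyl)-5,5,8a-trimethyl-4-[(2E,4E,6E)-octa-2,4,6-trienoyloxy]-1,4,4a,5,6,7,8,8a-octahydronaphthalene-1-carboxylate | C/C=C/C=C/C=C/C(=O)O[C@@H]1C=C(CO)[C@@](O)(C(=O)OCC[Si](C)(C)C)[C@@]2(C)CCCC(C)(C)[C@@H]12 | intermediate
16 | 2-(trimethylsilyl)ethyl (1R,4R,4aR,8aS)-2-formyl-1-hydroxy-5,5,8a-trimethyl-4-[(2E,4E,6E)-octa-2,4,6-trienoyloxy]-1,4,4a,5,6,7,8,8a-octahydronaphthalene-1-carboxylate | C/C=C/C=C/C=C/C(=O)O[C@@H]1C=C(C=O)[C@@](O)(C(=O)OCC[Si](C)(C)C)[C@@]2(C)CCCC(C)(C)[C@@H]12 | intermediate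
17 | tetrabutylammonium (1R,4R,4aR,8aS)-2-formyl-1-hydroxy-5,5,8a-trimethyl-4-[(2E,4E,6E)-octa-2,4,6-trienoyloxy]-1,4,4a,5,6,7,8,8a-octahydronaphthalene-1-carboxylate | CCCC[N+](CCCC)(CCCC)CCCC.C/C=C/C=C/C=C/C(=O)O[C@@H]1C=C(C=O)[C@@](O)(C(=O)[O-])[C@@]2(C)CCCC(C)(C)[C@@H]12 | intermediate
18 | (1R,4R,4aR,8aS)-2-formyl-1-hydroxy-5,5,8a-trimethyl-4-[(2E,4E,6E)-octa-2,4,6-trienoyloxy]-1,4,4a,5,6,7,8,8a-octahydronaphthalene-1-carboxylic acid | C/C=C/C=C/C=C/C(=O)O[C@@H]1C=C(C=O)[C@@](O)(C(=O)O)[C@@]2(C)CCCC(C)(C)[C@@H]12 | target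

**Step count and risks**

Total step count: 9. Longest linear sequence: 9 (1 → 18; 2 and 13 are bought).

Steps most likely to fail:

Step 3 (the new ring closure). Likely failure modes are simple hydrogenation of the isopropenyl group, loss of the halide, or reduction of the enone. The fallback uses known reactions only, leaves the route at 1 and rejoins it at 8. Carvone 1 is methylated (LiN(iPr)2, MeI) to (5S,6R)-2,6-dimethyl-5-(prop-1-en-2-yl)cyclohex-2-en-1-one F1. Fe(acac)3/PhSiH3 (EtOH, 60 °C) couples its isopropenyl group with acrolein in an MHAT Giese reaction, giving 4-[(1S,6R)-4,6-dimethyl-5-oxocyclohex-3-en-1-yl]-4-methylpentanal F2, which already carries the gem-dimethyl carbon and C3–C1. NaBH4 (MeOH/CH2Cl2, −78 °C) reduces only the aldehyde to (5S,6R)-5-(5-hydroxy-2-methylpentan-2-yl)-2,6-dimethylcyclohex-2-en-1-one F3, and I2/PPh3/imidazole gives (5S,6R)-5-(5-iodo-2-methylpentan-2-yl)-2,6-dimethylcyclohex-2-en-1-one F4. LiN(iPr)2 (THF/DMPU, −78 → 0 °C) then forms the cross-conjugated enolate, which closes ring A by intramolecular alkylation at C10; six-ring closure onto the enolate from the neighbouring carbon gives the cis ring fusion of 8.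

Step 8 (Riley oxidation). The intermediate alcohol 15 may lactonise onto the C11 ester, or the trienoate may suffer. The fallback replaces the selenium ene chemistry by radical bromination and halide oxidation at a stage where neither problem exists; it leaves the route at endoperoxide 11 (isolated by omitting the Zn/AcOH stage of step 6) and rejoins it at 16. NBS (hν, PhCF3, 25 °C) brominates the only abstractable allylic position (the bridgehead C6–H is protected by Bredt's rule), giving 2-(trimethylsilyl)ethyl (1R,4R,4aR,8aS)-2-(bromomethyl)-5,5,8a-trimethyl-1,4,4a,5,6,7,8,8a-octahydro-1,4-epidioxynaphthalene-1-carboxylate F12. IBX in DMSO (60 °C) converts the allylic bromide directly into 2-(trimethylsilyl)ethyl (1R,4R,4aR,8aS)-2-formyl-5,5,8a-trimethyl-1,4,4a,5,6,7,8,8a-octahydro-1,4-epidioxynaphthalene-1-carboxylate F13 without a free C12 alcohol. Thiourea (MeOH, 0 °C) cleaves the O–O bond to 2-(trimethylsilyl)ethyl (1R,4R,4aR,8aS)-2-formyl-1,4-dihydroxy-5,5,8a-trimethyl-1,4,4a,5,6,7,8,8a-octahydronaphthalene-1-carboxylate F14, and DCC/DMAP esterification with 13 gives 16.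

Step 6 (photooxygenation). The diene is deactivated by the conjugated ester and hindered at C9, so ene pathways may compete. The fallback takes the ester out of conjugation by a redox detour; it leaves the route at 10 and rejoins it at 14. iBu2AlH (CH2Cl2, −78 °C) gives [(4aR,8aS)-2,5,5,8a-tetramethyl-4a,5,6,7,8,8a-hexahydronaphthalen-1-yl]methanol F5, and TBSCl/imidazole gives tert-butyl(dimethyl){[(4aR,8aS)-2,5,5,8a-tetramethyl-4a,5,6,7,8,8a-hexahydronaphthalen-1-yl]methoxy}silane F6, now an electron-rich diene. Photooxygenation as in step 6 gives tert-butyl(dimethyl){[(1S,4R,4aR,8aS)-2,5,5,8a-tetramethyl-1,4,4a,5,6,7,8,8a-octahydro-1,4-epidioxynaphthalen-1-yl]methoxy}silane F7, reduced in the same flask (Zn, AcOH) to (1S,4R,4aR,8aS)-1-({[tert-butyl(dimethyl)silyl]oxy}methyl)-2,5,5,8a-tetramethyl-1,4,4a,5,6,7,8,8a-octahydronaphthalene-1,4-diol F8. DCC/DMAP with 13 gives (1R,4S,4aS,8aR)-4-({[tert-butyl(dimethyl)silyl]oxy}methyl)-4-hydroxy-3,4a,8,8-tetramethyl-1,4,4a,5,6,7,8,8a-octahydronaphthalen-1-yl (2E,4E,6E)-octa-2,4,6-trienoate F9. HF·pyridine gives (1R,4S,4aS,8aR)-4-hydroxy-4-(hydroxymethyl)-3,4a,8,8-tetramethyl-1,4,4a,5,6,7,8,8a-octahydronaphthalen-1-yl (2E,4E,6E)-octa-2,4,6-trienoate F10. TEMPO/PhI(OAc)2 (MeCN–water) oxidises the primary alcohol to (1S,4R,4aR,8aS)-1-hydroxy-2,5,5,8a-tetramethyl-4-[(2E,4E,6E)-octa-2,4,6-trienoyloxy]-1,4,4a,5,6,7,8,8a-octahydronaphthalene-1-carboxylic acid F11. 2-(Trimethylsilyl)ethyl 2,2,2-trichloroacetimidate (toluene, 80 °C) then esterifies the acid to 14.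

**Further compounds**

F1 | step 3 | (5S,6R)-2,6-dimethyl-5-(prop-1-en-2-yl)cyclohex-2-en-1-one | C=C(C)[C@H]1CC=C(C)C(=O)[C@@H]1C
F2 | step 3 | 4-[(1S,6R)-4,6-dimethyl-5-oxocyclohex-3-en-1-yl]-4-methylpentanal | O=CCCC(C)(C)[C@H]1CC=C(C)C(=O)[C@@H]1C
F3 | step 3 | (5S,6R)-5-(5-hydroxy-2-methylpentan-2-yl)-2,6-dimethylcyclohex-2-en-1-one | OCCCC(C)(C)[C@H]1CC=C(C)C(=O)[C@@H]1C
F4 | step 3 | (5S,6R)-5-(5-iodo-2-methylpentan-2-yl)-2,6-dimethylcyclohex-2-en-1-one | ICCCC(C)(C)[C@H]1CC=C(C)C(=O)[C@@H]1C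
F5 | step 6 | [(4aR,8aS)-2,5,5,8a-tetramethyl-4a,5,6,7,8,8a-hexahydronaphthalen-1-yl]methanol | C1=CC(C)=C(CO)[C@@]2(C)CCCC(C)(C)[C@@H]12
F6 | step 6 | tert-butyl(dimethyl){[(4aR,8aS)-2,5,5,8a-tetramethyl-4a,5,6,7,8,8a-hexahydronaphthalen-1-yl]methoxy}silane | C1=CC(C)=C(CO[Si](C)(C)C(C)(C)C)[C@@]2(C)CCCC(C)(C)[C@@H]12
F7 | step 6 | tert-butyl(dimethyl){[(1S,4R,4aR,8aS)-2,5,5,8a-tetramethyl-1,4,4a,5,6,7,8,8a-octahydro-1,4-epidioxynaphthalen-1-yl]methoxy}silane | O1[C@@H]2C=C(C)[C@@](O1)(CO[Si](C)(C)C(C)(C)C)[C@@]3(C)CCCC(C)(C)[C@@H]23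
F8 | step 6 | (1S,4R,4aR,8aS)-1-({[tert-butyl(dimethyl)silyl]oxy}methyl)-2,5,5,8a-tetramethyl-1,4,4a,5,6,7,8,8a-octahydronaphthalene-1,4-diol | O[C@@H]1C=C(C)[C@@](O)(CO[Si](C)(C)C(C)(C)C)[C@@]2(C)CCCC(C)(C)[C@@H]12
F9 | step 6 | (1R,4S,4aS,8aR)-4-({[tert-butyl(dimethyl)silyl]oxy}methyl)-4-hydroxy-3,4a,8,8-tetramethyl-1,4,4a,5,6,7,8,8a-octahydronaphthalen-1-yl (2E,4E,6E)-octa-2,4,6-trienoate | C/C=C/C=C/C=C/C(=O)O[C@@H]1C=C(C)[C@@](O)(CO[Si](C)(C)C(C)(C)C)[C@@]2(C)CCCC(C)(C)[C@@H]12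
F10 | step 6 | (1R,4S,4aS,8aR)-4-hydroxy-4-(hydroxymethyl)-3,4a,8,8-tetramethyl-1,4,4a,5,6,7,8,8a-octahydronaphthalen-1-yl (2E,4E,6E)-octa-2,4,6-trienoate | C/C=C/C=C/C=C/C(=O)O[C@@H]1C=C(C)[C@@](O)(CO)[C@@]2(C)CCCC(C)(C)[C@@H]12
F11 | step 6 | (1S,4R,4aR,8aS)-1-hydroxy-2,5,5,8a-tetramethyl-4-[(2E,4E,6E)-octa-2,4,6-trienoyloxy]-1,4,4a,5,6,7,8,8a-octahydronaphthalene-1-carboxylic acid | C/C=C/C=C/C=C/C(=O)O[C@@H]1C=C(C)[C@@](O)(C(=O)O)[C@@]2(C)CCCC(C)(C)[C@@H]12
F12 | step 8 | 2-(trimethylsilyl)ethyl (1R,4R,4aR,8aS)-2-(bromomethyl)-5,5,8a-trimethyl-1,4,4a,5,6,7,8,8a-octahydro-1,4-epidioxynaphthalene-1-carboxylate | O1[C@@H]2C=C(CBr)[C@@](O1)(C(=O)OCC[Si](C)(C)C)[C@@]3(C)CCCC(C)(C)[C@@H]23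
F13 | step 8 | 2-(trimethylsilyl)ethyl (1R,4R,4aR,8aS)-2-formyl-5,5,8a-trimethyl-1,4,4a,5,6,7,8,8a-octahydro-1,4-epidioxynaphthalene-1-carboxylate | O1[C@@H]2C=C(C=O)[C@@](O1)(C(=O)OCC[Si](C)(C)C)[C@@]3(C)CCCC(C)(C)[C@@H]23
F14 | step 8 | 2-(trimethylsilyl)ethyl (1R,4R,4aR,8aS)-2-formyl-1,4-dihydroxy-5,5,8a-trimethyl-1,4,4a,5,6,7,8,8a-octahydronaphthalene-1-carboxylate | O[C@@H]1C=C(C=O)[C@@](O)(C(=O)OCC[Si](C)(C)C)[C@@]2(C)CCCC(C)(C)[C@@H]12
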